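## Retrosynthetic overview

1. Isolophirachalcone ⇒ global desilylation ⇒ Heck coupling of a C-5 aryl triflate on the dihydrobenzofuran with a 2,4-bis(silyloxy)phenyl vinyl ketone (chalcone arm last).
2. Key step: both oxygen heterocycles are closed in one acid-mediated operation from an acyclic precursor. The tetrahydrofuran C–O bond forms at the more easily ionised 2,4-dioxygenated benzylic carbon, the dihydrobenzofuran C–O bond in the same flask. Dihydrobenzofuran C-2 and tetrahydrofuran C-2, C-4 and C-5 are set by equilibration. All arenes are bought; the only earlier ring is a transient lactol that is reopened.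
3. The three centres that cannot equilibrate are set by catalysts in the open chain: tetrahydrofuran C-3 (photoredox/enamine α-alkylation), the diarylmethine (rhodium conjugate arylation of an enal) and dihydrobenzofuran C-3 (enamine α-arylation with benzoquinone).
4. C–C disconnections (two aryl-Grignard additions to aldehydes, aldol, Suzuki) lead to 2,4-dihydroxyacetophenone, 4,6-dibromoresorcinol, 4-bromoresorcinol, benzoquinone, allyl alcohol and 4-silyloxyphenyl halides and aldehyde.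

Abbreviations: TBS = tert-butyldimethylsilyl; TES = triethylsilyl; ArA = 2,4-bis(TBS-oxy)phenyl; ArP = 4-(TBS-oxy)phenyl; X = (1RS,2R)-4-(ArA)-2-(ArP-methyl)-3-[(ArP)(TES-oxy)methyl]-4-oxo-1-(TBS-oxy)butyl (mixture also at C-3 and at the TES-oxy carbon); ArX = 2,4-bis(TBS-oxy)-5-X-phenyl; Y = (2R,3R,4R,5R)-4-(ArA-carbonyl)-3-(ArP-methyl)-5-(ArP)tetrahydrofuran-2-yl; ArY = 2,4-bis(TBS-oxy)-5-Y-phenyl.

Assumption: the silylated 4-halophenols, 4-silyloxybenzaldehyde and the alkenylboronate are bought as such, and each chiral catalyst is used in the enantiomeric series predicted by the published facial model (its mirror image if a sense proves opposite).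

## Route

Step 1
Reactants: 1 2,4-dihydroxyacetophenone
Product: 2 1-(ArA)ethanone
Conditions: TBSCl, imidazole, DMF, 40 °C
Reagents that add atoms: tert-butyldimethylsilyl chloride, CC(C)(C)[Si](C)(C)Cl
Why: Imidazole-promoted silylation (TBS protection) of both phenols, the hydrogen-bonded 2-OH needing the slight warming; no stereocentre is involved.

Step 2
Reactants: 2 1-(ArA)ethanone
Product: 4 2-bromo-1-(ArA)ethanone, via trimethylsilyl enol ether 3 (not isolated)
Conditions: LiN(SiMe3)2, Me3SiCl, THF, −78 °C; then NBS, −78 → 0 °C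
Reagents that add atoms: N-bromosuccinimide, O=C1CCC(=O)N1Br; chlorotrimethylsilane, C[Si](C)(C)Cl (silicon only in 3)
Why: Kinetic enolisation and O-silylation followed by electrophilic bromination of the enol ether (silyl enol ether α-halogenation) places bromine only on the methyl carbon and spares the electron-rich ring that free bromine would attack; no stereocentre is involved.

Step 3
Reactants: 5 tert-butyl(4-iodophenoxy)dimethylsilane; 6 allyl alcohol
Product: 7 3-(ArP)propanal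
Conditions: Pd(OAc)2 (2 mol %), NaHCO3, n-Bu4NCl, DMF, 40 °C
Reagents that add atoms: none
Why: Jeffery-type Heck reaction of the aryl iodide with allyl alcohol, in which β-hydride elimination towards the carbinol carbon and enol–aldehyde tautomerisation deliver the saturated 3-arylpropanal directly; no stereocentre is involved.

Step 4
Reactants: 7 3-(ArP)propanal (2 equiv); 4 2-bromo-1-(ArA)ethanone
Product: 8 (2R)-4-(ArA)-2-(ArP-methyl)-4-oxobutanal
Conditions: Ru(bpy)3Cl2 (0.5 mol %), (2R,5S)-2-tert-butyl-3,5-dimethylimidazolidin-4-one triflate salt (20 mol %), 2,6-lutidine, DMF, visible light, 23 °C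
Reagents that add atoms: none
Why: MacMillan photoredox organocatalytic α-alkylation of an aldehyde, in which the electrophilic phenacyl radical formed from 4 by single-electron reduction adds to the Si face of the chiral enamine of 7 (the Re face is screened by the catalyst methyl group), setting the (R) centre that becomes C-3 of the tetrahydrofuran.

Step 5
Reactants: 9 4,6-dibromoresorcinol
Product: 10 1,5-dibromo-2,4-bis(TBS-oxy)benzene
Conditions: TBSCl, imidazole, DMF, 23 °C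
Reagents that add atoms: tert-butyldimethylsilyl chloride, CC(C)(C)[Si](C)(C)Cl
Why: Imidazole-promoted silylation (TBS protection) of both phenols; no stereocentre is involved.

Step 6
Reactants: 10 1,5-dibromo-2,4-bis(TBS-oxy)benzene (1.2 equiv); 8 (2R)-4-(ArA)-2-(ArP-methyl)-4-oxobutanal
Product: 14 (3R,4RS)-1-(ArA)-4-[5-bromo-2,4-bis(TBS-oxy)phenyl]-3-(ArP-methyl)-4-(TBS-oxy)butan-1-one, via aryllithium 11 (not isolated), via arylmagnesium bromide 12 (not isolated), via bromomagnesium alkoxide 13 (not isolated)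
Conditions: n-BuLi, THF, −78 °C; MgBr2·OEt2; then 8, −78 °C; then TBSOTf, 2,6-lutidine, −78 → 0 °C
Reagents that add atoms: tert-butyldimethylsilyl triflate, CC(C)(C)[Si](C)(C)OS(=O)(=O)C(F)(F)F; n-butyllithium, [Li]CCCC (lithium only in 11); magnesium bromide, Br[Mg]Br (magnesium and bromide only in 12 and 13)
Why: Bromine–lithium exchange at one of the two equivalent bromides, transmetalation to the less basic Grignard reagent and 1,2-addition to the aldehyde, which is far more electrophilic than the electron-rich ortho-silyloxy aryl ketone, then silylation of the alkoxide; the new carbinol centre is formed as a mixture and is equilibrated later in step 14, while the α-centre survives because addition outruns enolisation at −78 °C.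

Step 7
Reactants: 14 (3R,4RS)-1-(ArA)-4-[5-bromo-2,4-bis(TBS-oxy)phenyl]-3-(ArP-methyl)-4-(TBS-oxy)butan-1-one; 15 4-(TBS-oxy)benzaldehyde
Product: 18 1-bromo-2,4-bis(TBS-oxy)-5-X-benzene, via lithium enolate 16 (not isolated), via lithium aldolate 17 (not isolated)
Conditions: LiN(SiMe3)2, THF, −78 °C; then 15; then TESOTf, −78 → −40 °C
Reagents that add atoms: triethylsilyl triflate, CC[Si](CC)(CC)OS(=O)(=O)C(F)(F)F; lithium bis(trimethylsilyl)amide, [Li]N([Si](C)(C)C)[Si](C)(C)C (lithium only in 16 and 17)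
Why: Crossed aldol addition of the kinetic lithium enolate, formed at the only enolisable position, to the non-enolisable aldehyde 15 with in situ silylation of the aldolate to prevent retro-aldol cleavage and β-elimination; the two new centres are left as mixtures because both are equilibrated in step 14.

Step 8
Reactants: 18 1-bromo-2,4-bis(TBS-oxy)-5-X-benzene; 19 (E)-2-(3,3-diethoxyprop-1-en-1-yl)-4,4,5,5-tetramethyl-1,3,2-dioxaborolane
Product: 21 (E)-3-(ArX)prop-2-enal, via diethyl acetal 20 (not isolated)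
Conditions: Pd(OAc)2 (5 mol %), SPhos (10 mol %), K3PO4, toluene/H2O 20:1, 60 °C; then 5% aq citric acid, THF, 0 °C
Reagents that add atoms: water, O
Why: Suzuki–Miyaura coupling of the aryl bromide with the (E)-alkenylboronate (geometry retained) under phosphate conditions that aryl silyl ethers tolerate, followed by rapid hydrolysis of the conjugated diethyl acetal by dilute citric acid to the (E)-enal; no stereocentre is formed.

Step 9
Reactants: 22 4-bromoresorcinol
Product: 23 1-bromo-2,4-bis(TBS-oxy)benzene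
Conditions: TBSCl, imidazole, DMF, 23 °C
Reagents that add atoms: tert-butyldimethylsilyl chloride, CC(C)(C)[Si](C)(C)Cl
Why: Imidazole-promoted silylation (TBS protection) of both phenols; no stereocentre is involved.

Step 10
Reactants: 23 1-bromo-2,4-bis(TBS-oxy)benzene
Product: 26 2,4-bis(TBS-oxy)phenylboronic acid, via aryllithium 24 (not isolated), via lithium arylborate 25 (not isolated)
Conditions: B(Oi-Pr)3, THF, −78 °C, then n-BuLi (in situ quench); dilute aq HCl to pH 5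
Reagents that add atoms: triisopropyl borate, CC(C)OB(OC(C)C)OC(C)C; water, O; n-butyllithium, [Li]CCCC (lithium only in 24 and 25)
Why: Bromine–lithium exchange with the borate present from the start (in situ quench, which outruns migration of silicon from oxygen to the ortho carbanion) and mild hydrolysis give the boronic acid; no stereocentre is involved.

Step 11
Reactants: 21 (E)-3-(ArX)prop-2-enal; 26 2,4-bis(TBS-oxy)phenylboronic acid (3 equiv)
Product: 27 (3R)-3-(ArA)-3-(ArX)propanal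
Conditions: [Rh(OH)(L)]2 (1.5 mol %), L = (1S,4S)-2,5-diphenylbicyclo[2.2.2]octa-2,5-diene, dioxane/H2O 10:1, 40 °C, no added base
Reagents that add atoms: none
Why: Hayashi–Miyaura rhodium-catalysed asymmetric 1,4-addition, in which the aryl–rhodium species carrying the C2-symmetric chiral diene inserts the enal at the Si face of C-β and the resulting oxa-π-allyl complex is protonated by water, so that the (R) diarylmethine centre is set by the catalyst, diene ligands keeping 1,2-addition to the aldehyde low.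

Step 12
Reactants: 27 (3R)-3-(ArA)-3-(ArX)propanal; 28 1,4-benzoquinone
Product: 30 (3R)-3-[(R)-(ArA)(ArX)methyl]-2,3-dihydrobenzofuran-2,5-diol (lactol; both C-2 epimers), via hydroquinone aldehyde 29 (not isolated)
Conditions: (S)-2-[diphenyl(trimethylsilyloxy)methyl]pyrrolidine (20 mol %), CH2Cl2/EtOH 4:1, H2O (2 equiv), −20 °C
Reagents that add atoms: none
Why: Organocatalytic α-arylation of an aldehyde with a quinone (enamine Michael addition to benzoquinone, aromatisation to the hydroquinone and hemiacetal closure), in which the diphenyl(silyloxy)methyl group screens the Re face of the E-enamine so that the quinone is attacked from the Si face, setting the (R) centre that becomes C-3 of the dihydrobenzofuran.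

Step 13
Reactants: 30 (3R)-3-[(R)-(ArA)(ArX)methyl]-2,3-dihydrobenzofuran-2,5-diol; 31 (4-bromophenoxy)(tert-butyl)dimethylsilane
Product: 33 (1RS,2R,3R)-3-(ArA)-3-(ArX)-2-(2,5-dihydroxyphenyl)-1-(ArP)propan-1-ol, via Grignard reagent 32 (not isolated)
Conditions: 31, Mg, THF; then 30 (32 in 5-fold excess), THF, −40 → 0 °C; aq NH4Cl
Reagents that add atoms: magnesium, [Mg] (only in 32)
Why: Grignard addition to the lactol, which opens to the hydroxy aldehyde once deprotonated (two equivalents are used up by the lactol and phenol protons), is faster at low temperature than attack on the hindered α-branched aryl ketone or α-deprotonation; the carbinol centre is formed as a mixture and is equilibrated in step 14.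

Step 14 (key step)
Reactants: 33 (1RS,2R,3R)-3-(ArA)-3-(ArX)-2-(2,5-dihydroxyphenyl)-1-(ArP)propan-1-ol
Product: 34 (2R,3R)-3-[(R)-(ArA)(ArY)methyl]-2-(ArP)-2,3-dihydrobenzofuran-5-ol
Conditions: TsOH·H2O (0.3 equiv), (CF3)2CHOH/CH2Cl2 1:4, 0.01 M, 0 → 23 °C
Reagents that add atoms: none
Why: Brønsted-acid ionisation of the two electron-rich benzylic C–O bonds in the ionising solvent gives 4-silyloxybenzyl-type cations that are trapped within the molecule, one by the only free ortho phenol to close the dihydrobenzofuran (5-exo, every competing ortho oxygen being silylated) and one by the triethylsilyl ether oxygen with loss of silicon to close the tetrahydrofuran (cationic cyclodehydration and desilylative etherification), and because both benzylic ether bonds reopen reversibly and the ketone α-centre epimerises through its enol, C-2 of the dihydrobenzofuran and C-2, C-4 and C-5 of the tetrahydrofuran settle in the most stable 2,3-trans and all-trans arrangements relative to the two fixed C-3 centres.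

Step 15
Reactants: 34 (2R,3R)-3-[(R)-(ArA)(ArY)methyl]-2-(ArP)-2,3-dihydrobenzofuran-5-ol
Product: 35 (2R,3R)-3-[(R)-(ArA)(ArY)methyl]-2-(ArP)-2,3-dihydrobenzofuran-5-yl triflate
Conditions: PhNTf2, Et3N, DMAP (cat), CH2Cl2, 0 → 23 °C
Reagents that add atoms: N-phenylbis(trifluoromethanesulfonimide), O=S(=O)(N(c1ccccc1)S(=O)(=O)C(F)(F)F)C(F)(F)F
Why: Chemoselective triflation of the only free phenol with the mild reagent N-phenyltriflimide; no stereocentre is changed.

Step 16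
Reactants: 2 1-(ArA)ethanone
Product: 36 1-(ArA)prop-2-en-1-one
Conditions: (CH2O)n, i-Pr2NH·CF3CO2H, THF, reflux
Reagents that add atoms: formaldehyde (from paraformaldehyde), C=O
Why: Mannich-type α-methylenation of the methyl ketone (aminomethylation by the iminium ion from formaldehyde and the ammonium salt, then β-elimination of the amine) gives the aryl vinyl ketone; no stereocentre is involved.

Step 17
Reactants: 35 aryl triflate; 36 1-(ArA)prop-2-en-1-one (3 equiv)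
Product: 37 (E)-1-(ArA)-3-{(2R,3R)-3-[(R)-(ArA)(ArY)methyl]-2-(ArP)-2,3-dihydrobenzofuran-5-yl}prop-2-en-1-one (undeca-TBS isolophirachalcone)
Conditions: Pd(OAc)2 (10 mol %), 1,3-bis(diphenylphosphino)propane (11 mol %), Et3N, DMF, 80 °C
Reagents that add atoms: none
Why: Mizoroki–Heck reaction of the aryl triflate with the electron-poor vinyl ketone, whose β-arylation and syn β-hydride elimination give only the (E)-enone; the stereocentres are untouched, the one base-labile centre (C-4 of the tetrahydrofuran) already being in its most stable configuration.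

Step 18
Reactants: 37 undeca-TBS isolophirachalcone
Product: 38 isolophirachalcone
Conditions: Bu4NF/AcOH 1:1 (15 equiv), THF, 0 → 23 °C
Reagents that add atoms: none
Why: Fluoride-induced cleavage of all eleven aryl silyl ethers, buffered with acetic acid so that phenoxides, which could open the benzylic ethers or add to the enone, never build up; no stereocentre is changed.

## Compound list

1 | 2,4-dihydroxyacetophenone | CC(=O)c1ccc(O)cc1O | starting material
2 | 1-(ArA)ethanone | CC(=O)c1ccc(O[Si](C)(C)C(C)(C)C)cc1O[Si](C)(C)C(C)(C)C | intermediate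
3 | trimethylsilyl enol ether of 2 | C=C(O[Si](C)(C)C)c1ccc(O[Si](C)(C)C(C)(C)C)cc1O[Si](C)(C)C(C)(C)C | intermediate
4 | 2-bromo-1-(ArA)ethanone | O=C(CBr)c1ccc(O[Si](C)(C)C(C)(C)C)cc1O[Si](C)(C)C(C)(C)C | intermediate
5 | tert-butyl(4-iodophenoxy)dimethylsilane | CC(C)(C)[Si](C)(C)Oc1ccc(I)cc1 | starting material
6 | allyl alcohol | C=CCO | starting material
7 | 3-(ArP)propanal | O=CCCc1ccc(O[Si](C)(C)C(C)(C)C)cc1 | intermediate
8 | (2R)-4-(ArA)-2-(ArP-methyl)-4-oxobutanal | O=C[C@H](Cc1ccc(O[Si](C)(C)C(C)(C)C)cc1)CC(=O)c1ccc(O[Si](C)(C)C(C)(C)C)cc1O[Si](C)(C)C(C)(C)C | intermediate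
9 | 4,6-dibromoresorcinol | Oc1cc(O)c(Br)cc1Br | starting material
10 | 1,5-dibromo-2,4-bis(TBS-oxy)benzene | CC(C)(C)[Si](C)(C)Oc1cc(O[Si](C)(C)C(C)(C)C)c(Br)cc1Br | intermediate
11 | 5-bromo-2,4-bis(TBS-oxy)phenyllithium | [Li]c1cc(Br)c(O[Si](C)(C)C(C)(C)C)cc1O[Si](C)(C)C(C)(C)C | intermediate
12 | 5-bromo-2,4-bis(TBS-oxy)phenylmagnesium bromide | Br[Mg]c1cc(Br)c(O[Si](C)(C)C(C)(C)C)cc1O[Si](C)(C)C(C)(C)C | intermediate
13 | bromomagnesium alkoxide of the adduct of 12 with 8 (3R; carbinol carbon both epimers) | Br[Mg]OC(c1cc(Br)c(O[Si](C)(C)C(C)(C)C)cc1O[Si](C)(C)C(C)(C)C)[C@H](Cc1ccc(O[Si](C)(C)C(C)(C)C)cc1)CC(=O)c1ccc(O[Si](C)(C)C(C)(C)C)cc1O[Si](C)(C)C(C)(C)C | intermediate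
14 | (3R,4RS)-1-(ArA)-4-[5-bromo-2,4-bis(TBS-oxy)phenyl]-3-(ArP-methyl)-4-(TBS-oxy)butan-1-one | CC(C)(C)[Si](C)(C)OC(c1cc(Br)c(O[Si](C)(C)C(C)(C)C)cc1O[Si](C)(C)C(C)(C)C)[C@H](Cc1ccc(O[Si](C)(C)C(C)(C)C)cc1)CC(=O)c1ccc(O[Si](C)(C)C(C)(C)C)cc1O[Si](C)(C)C(C)(C)C | intermediate
15 | 4-(TBS-oxy)benzaldehyde | O=Cc1ccc(O[Si](C)(C)C(C)(C)C)cc1 | starting material
16 | lithium enolate of 14 (enolised at C-2) | CC(C)(C)[Si](C)(C)OC(c1cc(Br)c(O[Si](C)(C)C(C)(C)C)cc1O[Si](C)(C)C(C)(C)C)[C@H](Cc1ccc(O[Si](C)(C)C(C)(C)C)cc1)C=C(O[Li])c1ccc(O[Si](C)(C)C(C)(C)C)cc1O[Si](C)(C)C(C)(C)C | intermediate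
17 | lithium aldolate from 16 and 15 (new centres as mixtures) | CC(C)(C)[Si](C)(C)OC(c1cc(Br)c(O[Si](C)(C)C(C)(C)C)cc1O[Si](C)(C)C(C)(C)C)[C@H](Cc1ccc(O[Si](C)(C)C(C)(C)C)cc1)C(C(O[Li])c1ccc(O[Si](C)(C)C(C)(C)C)cc1)C(=O)c1ccc(O[Si](C)(C)C(C)(C)C)cc1O[Si](C)(C)C(C)(C)C | intermediate
18 | 1-bromo-2,4-bis(TBS-oxy)-5-X-benzene | CC(C)(C)[Si](C)(C)OC(c1cc(Br)c(O[Si](C)(C)C(C)(C)C)cc1O[Si](C)(C)C(C)(C)C)[C@H](Cc1ccc(O[Si](C)(C)C(C)(C)C)cc1)C(C(O[Si](CC)(CC)CC)c1ccc(O[Si](C)(C)C(C)(C)C)cc1)C(=O)c1ccc(O[Si](C)(C)C(C)(C)C)cc1O[Si](C)(C)C(C)(C)C | intermediate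
19 | (E)-2-(3,3-diethoxyprop-1-en-1-yl)-4,4,5,5-tetramethyl-1,3,2-dioxaborolane | CCOC(OCC)/C=C/B1OC(C)(C)C(C)(C)O1 | starting material
20 | (E)-1-(3,3-diethoxyprop-1-en-1-yl)-2,4-bis(TBS-oxy)-5-X-benzene | CC(C)(C)[Si](C)(C)OC(c1cc(/C=C/C(OCC)OCC)c(O[Si](C)(C)C(C)(C)C)cc1O[Si](C)(C)C(C)(C)C)[C@H](Cc1ccc(O[Si](C)(C)C(C)(C)C)cc1)C(C(O[Si](CC)(CC)CC)c1ccc(O[Si](C)(C)C(C)(C)C)cc1)C(=O)c1ccc(O[Si](C)(C)C(C)(C)C)cc1O[Si](C)(C)C(C)(C)C | intermediate
21 | (E)-3-(ArX)prop-2-enal | CC(C)(C)[Si](C)(C)OC(c1cc(/C=C/C=O)c(O[Si](C)(C)C(C)(C)C)cc1O[Si](C)(C)C(C)(C)C)[C@H](Cc1ccc(O[Si](C)(C)C(C)(C)C)cc1)C(C(O[Si](CC)(CC)CC)c1ccc(O[Si](C)(C)C(C)(C)C)cc1)C(=O)c1ccc(O[Si](C)(C)C(C)(C)C)cc1O[Si](C)(C)C(C)(C)C | intermediate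
22 | 4-bromoresorcinol | Oc1ccc(Br)c(O)c1 | starting material
23 | 1-bromo-2,4-bis(TBS-oxy)benzene | CC(C)(C)[Si](C)(C)Oc1ccc(Br)c(O[Si](C)(C)C(C)(C)C)c1 | intermediate
24 | 2,4-bis(TBS-oxy)phenyllithium | [Li]c1ccc(O[Si](C)(C)C(C)(C)C)cc1O[Si](C)(C)C(C)(C)C | intermediate
25 | lithium (ArA)triisopropoxyborate | [Li+].CC(C)O[B-](OC(C)C)(OC(C)C)c1ccc(O[Si](C)(C)C(C)(C)C)cc1O[Si](C)(C)C(C)(C)C | intermediate
26 | 2,4-bis(TBS-oxy)phenylboronic acid | OB(O)c1ccc(O[Si](C)(C)C(C)(C)C)cc1O[Si](C)(C)C(C)(C)C | intermediate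
27 | (3R)-3-(ArA)-3-(ArX)propanal | O=CC[C@H](c1ccc(O[Si](C)(C)C(C)(C)C)cc1O[Si](C)(C)C(C)(C)C)c1cc(C(O[Si](C)(C)C(C)(C)C)[C@H](Cc2ccc(O[Si](C)(C)C(C)(C)C)cc2)C(C(O[Si](CC)(CC)CC)c2ccc(O[Si](C)(C)C(C)(C)C)cc2)C(=O)c2ccc(O[Si](C)(C)C(C)(C)C)cc2O[Si](C)(C)C(C)(C)C)c(O[Si](C)(C)C(C)(C)C)cc1O[Si](C)(C)C(C)(C)C | intermediate
28 | 1,4-benzoquinone | O=C1C=CC(=O)C=C1 | starting material
29 | (2R,3R)-2-(2,5-dihydroxyphenyl)-3-(ArA)-3-(ArX)propanal | O=C[C@@H](c1cc(O)ccc1O)[C@H](c1ccc(O[Si](C)(C)C(C)(C)C)cc1O[Si](C)(C)C(C)(C)C)c1cc(C(O[Si](C)(C)C(C)(C)C)[C@H](Cc2ccc(O[Si](C)(C)C(C)(C)C)cc2)C(C(O[Si](CC)(CC)CC)c2ccc(O[Si](C)(C)C(C)(C)C)cc2)C(=O)c2ccc(O[Si](C)(C)C(C)(C)C)cc2O[Si](C)(C)C(C)(C)C)c(O[Si](C)(C)C(C)(C)C)cc1O[Si](C)(C)C(C)(C)C | intermediate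
30 | (3R)-3-[(R)-(ArA)(ArX)methyl]-2,3-dihydrobenzofuran-2,5-diol (both C-2 epimers) | Oc1ccc2c(c1)[C@@H]([C@H](c1ccc(O[Si](C)(C)C(C)(C)C)cc1O[Si](C)(C)C(C)(C)C)c1cc(C(O[Si](C)(C)C(C)(C)C)[C@H](Cc3ccc(O[Si](C)(C)C(C)(C)C)cc3)C(C(O[Si](CC)(CC)CC)c3ccc(O[Si](C)(C)C(C)(C)C)cc3)C(=O)c3ccc(O[Si](C)(C)C(C)(C)C)cc3O[Si](C)(C)C(C)(C)C)c(O[Si](C)(C)C(C)(C)C)cc1O[Si](C)(C)C(C)(C)C)C(O)O2 | intermediate
31 | (4-bromophenoxy)(tert-butyl)dimethylsilane | CC(C)(C)[Si](C)(C)Oc1ccc(Br)cc1 | starting material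
32 | 4-(TBS-oxy)phenylmagnesium bromide | CC(C)(C)[Si](C)(C)Oc1ccc([Mg]Br)cc1 | intermediate
33 | (1RS,2R,3R)-3-(ArA)-3-(ArX)-2-(2,5-dihydroxyphenyl)-1-(ArP)propan-1-ol | Oc1ccc(O)c(c1)[C@@H]([C@H](c1ccc(O[Si](C)(C)C(C)(C)C)cc1O[Si](C)(C)C(C)(C)C)c1cc(C(O[Si](C)(C)C(C)(C)C)[C@H](Cc2ccc(O[Si](C)(C)C(C)(C)C)cc2)C(C(O[Si](CC)(CC)CC)c2ccc(O[Si](C)(C)C(C)(C)C)cc2)C(=O)c2ccc(O[Si](C)(C)C(C)(C)C)cc2O[Si](C)(C)C(C)(C)C)c(O[Si](C)(C)C(C)(C)C)cc1O[Si](C)(C)C(C)(C)C)C(O)c1ccc(O[Si](C)(C)C(C)(C)C)cc1 | intermediate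
34 | (2R,3R)-3-[(R)-(ArA)(ArY)methyl]-2-(ArP)-2,3-dihydrobenzofuran-5-ol | Oc1ccc2c(c1)[C@@H]([C@H](c1ccc(O[Si](C)(C)C(C)(C)C)cc1O[Si](C)(C)C(C)(C)C)c1cc([C@@H]3O[C@@H](c4ccc(O[Si](C)(C)C(C)(C)C)cc4)[C@H](C(=O)c4ccc(O[Si](C)(C)C(C)(C)C)cc4O[Si](C)(C)C(C)(C)C)[C@H]3Cc3ccc(O[Si](C)(C)C(C)(C)C)cc3)c(O[Si](C)(C)C(C)(C)C)cc1O[Si](C)(C)C(C)(C)C)[C@H](c1ccc(O[Si](C)(C)C(C)(C)C)cc1)O2 | intermediate
35 | 5-O-triflate of 34 | FC(F)(F)S(=O)(=O)Oc1ccc2c(c1)[C@@H]([C@H](c1ccc(O[Si](C)(C)C(C)(C)C)cc1O[Si](C)(C)C(C)(C)C)c1cc([C@@H]3O[C@@H](c4ccc(O[Si](C)(C)C(C)(C)C)cc4)[C@H](C(=O)c4ccc(O[Si](C)(C)C(C)(C)C)cc4O[Si](C)(C)C(C)(C)C)[C@H]3Cc3ccc(O[Si](C)(C)C(C)(C)C)cc3)c(O[Si](C)(C)C(C)(C)C)cc1O[Si](C)(C)C(C)(C)C)[C@H](c1ccc(O[Si](C)(C)C(C)(C)C)cc1)O2 | intermediate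
36 | 1-(ArA)prop-2-en-1-one | C=CC(=O)c1ccc(O[Si](C)(C)C(C)(C)C)cc1O[Si](C)(C)C(C)(C)C | intermediate
37 | undeca-TBS isolophirachalcone | O=C(/C=C/c1ccc2c(c1)[C@@H]([C@H](c1ccc(O[Si](C)(C)C(C)(C)C)cc1O[Si](C)(C)C(C)(C)C)c1cc([C@@H]3O[C@@H](c4ccc(O[Si](C)(C)C(C)(C)C)cc4)[C@H](C(=O)c4ccc(O[Si](C)(C)C(C)(C)C)cc4O[Si](C)(C)C(C)(C)C)[C@H]3Cc3ccc(O[Si](C)(C)C(C)(C)C)cc3)c(O[Si](C)(C)C(C)(C)C)cc1O[Si](C)(C)C(C)(C)C)[C@H](c1ccc(O[Si](C)(C)C(C)(C)C)cc1)O2)c1ccc(O[Si](C)(C)C(C)(C)C)cc1O[Si](C)(C)C(C)(C)C | intermediate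
38 | isolophirachalcone | O=C(/C=C/c1ccc2c(c1)[C@@H]([C@H](c1ccc(O)cc1O)c1cc([C@@H]3O[C@@H](c4ccc(O)cc4)[C@H](C(=O)c4ccc(O)cc4O)[C@H]3Cc3ccc(O)cc3)c(O)cc1O)[C@H](c1ccc(O)cc1)O2)c1ccc(O)cc1O | target

## Step count and risk

Total step count: 18. Longest linear sequence: 13 steps (1, 2, 4, 6, 7, 8, 11, 12, 13, 14, 15, 17, 18).

The three steps most likely to fail, each with one fallback:

Step 14 (double cyclisation). Risks are chroman formation through participation of a silylated ortho oxygen, elimination at the benzylic cations (which would scramble a C-3 centre), loss of para silyl groups and over-dehydration to a furan. The fallback sets out from 33 and returns at 34. The two aliphatic silyl ethers of 33 are removed with pyridine-buffered HF·pyridine in THF at 0 °C (aryl TBS ethers survive) to give the pentaol F1. F1 is then closed under neutral Mitsunobu conditions (PPh3, diisopropyl azodicarboxylate, THF, high dilution), where only the free phenol next to the side chain and the free carbinols can react. Both rings again form in one operation, but by SN2 redox condensation instead of ionisation. The epimer mixture at dihydrobenzofuran C-2 and at the tetrahydrofuran carbons is then converged on 34 with DBU (ketone α-centre) and a trace of acid that now only has to reopen and reclose existing rings.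

Step 12 (α-arylation with benzoquinone). The enamine must form and react beside a diarylmethine that carries two ortho-silyloxy aryl groups. The fallback sets out from 27 and returns at 30. Aldehyde 27 is converted with TBSOTf and Et3N into the silyl enol ether F2, which adds to benzoquinone 28 in a Lewis-acid-promoted Mukaiyama–Michael reaction (BF3·OEt2, CH2Cl2, −78 °C). Aromatisation and loss of the silyl group on work-up give lactol 30. Facial control then comes from the neighbouring diarylmethine centre (minimised allylic strain) instead of from an amine catalyst, and the unwanted C-3 epimer is removed by chromatography.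

Step 11 (rhodium conjugate arylation). Both partners carry ortho-silyloxy groups, which slows transmetalation and favours protodeboronation. The fallback sets out from 21 and returns at 27. Enal 21 is condensed with tert-butyl L-tert-leucinate (MgSO4, CH2Cl2) to the aldimine F3 (Koga auxiliary). The Grignard reagent F4, made from bromide 23 and Mg, adds 1,4 to F3 through a magnesium chelate at −55 °C to give the magnesium enamide F5, and mild hydrolysis with aqueous citric acid releases 27 and the recoverable amino ester. The antipodal amino ester is used if the chelate model delivers the wrong face.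

## Further compounds

F1 | step 14 | pentaol: 33 with the aliphatic TBS and TES ethers replaced by OH | Oc1ccc(O)c(c1)[C@@H]([C@H](c1ccc(O[Si](C)(C)C(C)(C)C)cc1O[Si](C)(C)C(C)(C)C)c1cc(C(O)[C@H](Cc2ccc(O[Si](C)(C)C(C)(C)C)cc2)C(C(O)c2ccc(O[Si](C)(C)C(C)(C)C)cc2)C(=O)c2ccc(O[Si](C)(C)C(C)(C)C)cc2O[Si](C)(C)C(C)(C)C)c(O[Si](C)(C)C(C)(C)C)cc1O[Si](C)(C)C(C)(C)C)C(O)c1ccc(O[Si](C)(C)C(C)(C)C)cc1
F2 | step 12 | tert-butyldimethylsilyl enol ether of 27 | CC(C)(C)[Si](C)(C)OC=C[C@H](c1ccc(O[Si](C)(C)C(C)(C)C)cc1O[Si](C)(C)C(C)(C)C)c1cc(C(O[Si](C)(C)C(C)(C)C)[C@H](Cc2ccc(O[Si](C)(C)C(C)(C)C)cc2)C(C(O[Si](CC)(CC)CC)c2ccc(O[Si](C)(C)C(C)(C)C)cc2)C(=O)c2ccc(O[Si](C)(C)C(C)(C)C)cc2O[Si](C)(C)C(C)(C)C)c(O[Si](C)(C)C(C)(C)C)cc1O[Si](C)(C)C(C)(C)C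
F3 | step 11 | aldimine of 21 with tert-butyl L-tert-leucinate | CC(C)(C)OC(=O)[C@@H](N=C/C=C/c1cc(C(O[Si](C)(C)C(C)(C)C)[C@H](Cc2ccc(O[Si](C)(C)C(C)(C)C)cc2)C(C(O[Si](CC)(CC)CC)c2ccc(O[Si](C)(C)C(C)(C)C)cc2)C(=O)c2ccc(O[Si](C)(C)C(C)(C)C)cc2O[Si](C)(C)C(C)(C)C)c(O[Si](C)(C)C(C)(C)C)cc1O[Si](C)(C)C(C)(C)C)C(C)(C)C
F4 | step 11 | 2,4-bis(TBS-oxy)phenylmagnesium bromide | Br[Mg]c1ccc(O[Si](C)(C)C(C)(C)C)cc1O[Si](C)(C)C(C)(C)C
F5 | step 11 | bromomagnesium enamide from 1,4-addition of F4 to F3 | CC(C)(C)OC(=O)[C@@H](N([Mg]Br)C=C[C@H](c1ccc(O[Si](C)(C)C(C)(C)C)cc1O[Si](C)(C)C(C)(C)C)c1cc(C(O[Si](C)(C)C(C)(C)C)[C@H](Cc2ccc(O[Si](C)(C)C(C)(C)C)cc2)C(C(O[Si](CC)(CC)CC)c2ccc(O[Si](C)(C)C(C)(C)C)cc2)C(=O)c2ccc(O[Si](C)(C)C(C)(C)C)cc2O[Si](C)(C)C(C)(C)C)c(O[Si](C)(C)C(C)(C)C)cc1O[Si](C)(C)C(C)(C)C)C(C)(C)C
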